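**Plan**
1. Retrosynthetic cuts, in order: the C8–O tiglate ester; C1=O and C9–OH re-closed as a 4,5-dihydroisoxazole (C1=N–O–C9); C7–C8, which opens the ten-membered ring; C6–C7 with O–C12, which opens the butenolide; C1–C10 with C9–O, which opens the isoxazoline.
2. Enabling feature: the butenolide β-carbon C7 lies between two oxygen-bearing sp3 carbons, C6 (lactone O, five-membered ring) and C8 (ester O, ten-membered ring). C7 is therefore a 1,1-alkenyl dianion joined to two aldehydes. A 3-bromo-3-iodoacrylate that already carries C11, C12 and C13–OAc plays this part, reacting at C–I first and C–Br second.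
3. Forward order of rings: the isoxazoline forms first (nitrile oxide from the C1 aldehyde of ozonised neryl acetate plus (E)-crotyl alcohol). The butenolide follows (Ni/Cr addition of C–I to the C6 enal, then lactonisation). The carbocycle comes last (Ni/Cr addition of C–Br to the C8 aldehyde).
4. Stereochemistry: C9/C10 come from a tartrate/zinc-controlled suprafacial cycloaddition to the E-alkene (anti pattern). C6 and C8 come from ligand-controlled Ni/Cr additions, with C8 reinforced by chelation to the isoxazoline. The Z C4=C5 bond and the E tiglate are bought in with neryl acetate and tiglic acid.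
5. End game: the only free hydroxyl (C8) takes the tiglate, then N–O cleavage and hydrolysis release C1=O and C9–OH together.

Key step: step 11

Numbering: germacrane numbering is used throughout. C1 is the ring ketone carbon, C2/C3 are CH2, C4 is C(CH3)=, C5 is =CH, C6 is the lactone O–CH, C7 is the butenolide β-carbon, C8 is CH–O-tigloyl, C9 is CHOH, C10 is CHCH3, C11 is the butenolide α-carbon, C12 is the lactone C=O, C13 is CH2OAc. "dmphen" means 2,9-dimethyl-1,10-phenanthroline.
Assumption: the sense of induction of the chiral controllers (tartrate, oxazoline–sulfonamide ligand in the additions of 14) is taken from the closest simple substrates. The antipodal controller is used if the sense proves opposite. For the Ni/Cr ring closures, the enantiomer of the ligand is chosen so that the 8R alcohol is formed.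

**Step 1**
Reactants: 1 neryl acetate
Product: 2 (2Z)-3-methyl-6-oxohex-2-en-1-yl acetate
Conditions: O3 (1.0 equiv, dye end point), CH2Cl2, −78 °C; Me2S
Reagents that add atoms: ozone, [O-][O+]=O
Why: Chemoselective ozonolysis should cleave only the distal isopropylidene alkene, which is much more electron-rich than the alkene deactivated by the allylic acetate, and leave the Z geometry untouched.

**Step 2**
Reactants: 2 (2Z)-3-methyl-6-oxohex-2-en-1-yl acetate
Product: 3 (2Z)-6-(hydroxyimino)-3-methylhex-2-en-1-yl acetate
Conditions: NH2OH·HCl, NaOAc, EtOH–H2O, 0 °C to rt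
Reagents that add atoms: hydroxylamine hydrochloride, NO.Cl
Why: Oxime condensation of an unhindered aldehyde under acetate buffer leaves the ester and alkene inert, and the oxime geometry is of no consequence.

**Step 3**
Reactants: 3 (2Z)-6-(hydroxyimino)-3-methylhex-2-en-1-yl acetate; 4 (E)-but-2-en-1-ol
Product: 7 (4R,5R)-isoxazoline acetate, via hydroximoyl chloride 5 (not isolated), via nitrile oxide 6 (not isolated)
Conditions: (i) NCS, DMF, 0 °C to rt; (ii) 4, Et2Zn (1 equiv), then (R,R)-diisopropyl tartrate (1 equiv), then Et2Zn (1 equiv), CHCl3, 1,4-dioxane (cat.), 0 °C, then crude 5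
Reagents that add atoms: none
Why: In this metal-alkoxide-directed asymmetric nitrile oxide [3+2] cycloaddition, zinc bridges the allylic alkoxide and the nitrile oxide oxygen so that O bonds to C9 and C1 to C10, suprafacial addition to the E-alkene sets the trans-4,5 (anti C9/C10) relation, and the tartrate on the dinuclear zinc template selects the face that gives 4R,5R.

**Step 4**
Reactants: 7 (4R,5R)-isoxazoline acetate
Product: 8 (4R,5R)-isoxazoline diol
Conditions: K2CO3 (cat.), MeOH, 0 °C
Reagents that add atoms: none
Why: Base-catalysed methanolysis of a primary acetate does not touch the isoxazoline, its stereocentres or the alkene.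

**Step 5**
Reactants: 8 (4R,5R)-isoxazoline diol
Product: 9 (4R,5R)-isoxazoline Z-enal
Conditions: activated MnO2, CH2Cl2, rt
Reagents that add atoms: none
Why: MnO2 oxidises only the allylic primary alcohol and leaves the saturated one, and the neutral heterogeneous medium should keep the Z-enal from isomerising.

**Step 6**
Reactants: 10 ethyl 3-bromo-2-oxopropanoate
Product: 11 ethyl 3-acetoxy-2-oxopropanoate
Conditions: KOAc, 18-crown-6 (cat.), MeCN, rt
Reagents that add atoms: potassium acetate, CC(=O)[O-].[K+]
Why: This is an SN2 displacement of a highly activated α-keto bromide by acetate, and it installs the C13 acetate at the outset.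

**Step 7**
Reactants: 11 ethyl 3-acetoxy-2-oxopropanoate
Product: 12 ethyl 2-(acetoxymethyl)-3,3-dibromoprop-2-enoate
Conditions: CBr4, PPh3, CH2Cl2, 0 °C
Reagents that add atoms: carbon tetrabromide, BrC(Br)(Br)Br
Why: The Ramirez dibromoolefination works well on electrophilic α-keto esters and delivers C7 as a CBr2 unit with no geometric issue.

**Step 8**
Reactants: 12 ethyl 2-(acetoxymethyl)-3,3-dibromoprop-2-enoate
Product: 14 ethyl (2Z)-2-(acetoxymethyl)-3-bromo-3-iodoprop-2-enoate, via magnesium carbenoid 13 (not isolated)
Conditions: i-PrMgCl (1.05 equiv), THF–Et2O, −78 °C; I2, −78 °C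
Reagents that add atoms: iodine, II
Why: Ester-directed Br/Mg exchange removes the bromine cis to CO2Et because the carbonyl chelates magnesium, and iodinolysis with retention places iodine cis to the ester, while at −78 °C both esters and the carbenoid persist.

**Step 9**
Reactants: 9 (4R,5R)-isoxazoline Z-enal; 14 ethyl (2Z)-2-(acetoxymethyl)-3-bromo-3-iodoprop-2-enoate
Product: 16 (5R)-4-bromobutenolide alcohol, via hydroxy ester 15 (not isolated)
Conditions: 14 (1.5 equiv), CrCl2 (10 mol %), (S)-oxazoline–sulfonamide ligand (11 mol %), proton sponge (11 mol %), NiCl2·dmphen (0.5 mol %), Mn (2 equiv), Cp2ZrCl2 (2.2 equiv), LiCl, MeCN, rt; then PPTS (cat.), CH2Cl2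
Reagents that add atoms: none
Why: Proposed new method: Ni(0) should insert only into the weaker C–I bond of 14; transmetallation gives an α-bromoalkenylchromium(III) carbenoid held cis to the ester by C=O→Cr chelation; it adds 1,2 to the enal under the chiral Cr ligand (Si face, 6R), and the alkoxide, cis to CO2Et, lactonises with loss of ethanol; the closest known reaction types are the catalytic asymmetric Nozaki–Hiyama–Kishi coupling of β-iodoacrylates, the addition of α-haloalkenylchromium carbenoids to aldehydes, and the magnesium-carbenoid route from 3,3-dibromoacrylates and aldehydes to 4-bromobutenolides; low nickel loading and excess 14 should keep the C–Br bond of the product untouched, and the free primary hydroxyl is carried as its zirconium alkoxide.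

**Step 10**
Reactants: 16 (5R)-4-bromobutenolide alcohol
Product: 17 (5R)-4-bromobutenolide aldehyde
Conditions: Dess–Martin periodinane (1.2 equiv), CH2Cl2, 0 °C; used without delay
Reagents that add atoms: none
Why: Dess–Martin oxidation converts the only hydroxyl into the C8 aldehyde under near-neutral conditions that should spare C9, the acidic C6–H and the vinylogous acyl bromide.

**Step 11**
Reactants: 17 (5R)-4-bromobutenolide aldehyde
Product: 19 tricyclic allylic alcohol (6R,8R,9R,10R), via alkenylchromium 18 (not isolated)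
Conditions: CrCl3 (20 mol %), oxazoline–sulfonamide ligand (22 mol %, enantiomer giving 8R), Et3N (40 mol %), NiCl2·dmphen (10 mol %), Cp2ZrCl2 (1.5 equiv), LiCl, n-Bu4NPF6, MeCN, undivided cell, Al(+)/Ni foam(−), constant current matched to syringe-pump addition of 17 (final 2 mM), rt; aq. potassium serinate work-up
Reagents that add atoms: none
Why: Cathodically regenerated Cr(II) reduces Ni(II) to Ni(0), which inserts into the activated C7–Br bond; transmetallation gives the alkenylchromium(III) species 18, which adds to the C8 aldehyde, and Cp2ZrCl2 releases chromium from the alkoxide for turnover. The closest known reaction types are the intramolecular Nozaki–Hiyama–Kishi macrocyclisation of haloalkene aldehydes (ten-membered rings included), the Ni/Cr coupling of β-haloacrylates, and the electrochemical ligand-controlled catalytic variant of this coupling. The ten-membered carbocycle closes in the 10-exo-trig mode (C=O exocyclic), giving the butenolide-fused, N–O-bridged bicyclo[7.2.1] frame, and slow addition against a current-limited Cr(II) supply favours ring closure over dimerisation. C8 is the only new stereocentre: Re-face attack (8R, syn to C9–O) is what a Cram chelate of Cr(III) between the aldehyde O and the isoxazoline O/N predicts, and the ligand is chosen in the matched sense. Chemoselectivity rests on the substrate, because organochromium(III) adds only to the aldehyde (lactone, acetate and C=N are spectators), the isoxazoline locks the ketone and the C9 oxygen against retro-aldol, β-elimination and C10 epimerisation, and the low standing Cr(II) level spares the N–O bond and the allylic esters. The step thus delivers the ring, C8 and the single free hydroxyl that must take the tiglate.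

**Step 12**
Reactants: 19 tricyclic allylic alcohol (6R,8R,9R,10R); 20 tiglic acid
Product: 21 tricyclic tiglate
Conditions: DCC, DMAP (0.3 equiv), CH2Cl2, 0 °C to rt
Reagents that add atoms: none
Why: Steglich esterification acylates the only hydroxyl with retention at C8, the E-configured acid is the stable isomer, and the weakly basic medium should not epimerise C6.

**Step 13**
Reactants: 21 tricyclic tiglate
Product: 23 target CNP0281168.1, via hydroxy imine 22 (not isolated)
Conditions: Mo(CO)6 (1.2 equiv), MeCN–H2O (15:1), 80 °C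
Reagents that add atoms: water, O
Why: Mo(CO)6-mediated reductive N–O cleavage of the isoxazoline followed by in situ imine hydrolysis releases the C1 ketone and C9 hydroxyl without touching C9 or C10, and the method is known to tolerate esters, enoates and trisubstituted alkenes.

**Compound list**
1 | neryl acetate, (2Z)-3,7-dimethylocta-2,6-dien-1-yl acetate | CC(C)=CCC/C(C)=C\COC(C)=O | starting material
2 | (2Z)-3-methyl-6-oxohex-2-en-1-yl acetate | O=CCC/C(C)=C\COC(C)=O | intermediate
3 | (2Z)-6-(hydroxyimino)-3-methylhex-2-en-1-yl acetate (oxime geometry not defined) | ON=CCC/C(C)=C\COC(C)=O | intermediate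
4 | (E)-but-2-en-1-ol (crotyl alcohol) | C/C=C/CO | starting material
5 | (2Z)-6-chloro-6-(hydroxyimino)-3-methylhex-2-en-1-yl acetate | ON=C(Cl)CC/C(C)=C\COC(C)=O | intermediate
6 | (4Z)-6-acetoxy-4-methylhex-4-enenitrile oxide | [O-][N+]#CCC/C(C)=C\COC(C)=O | intermediate
7 | (2Z)-5-[(4R,5R)-5-(hydroxymethyl)-4-methyl-4,5-dihydro-1,2-oxazol-3-yl]-3-methylpent-2-en-1-yl acetate | OC[C@@H]1ON=C(CC/C(C)=C\COC(C)=O)[C@H]1C | intermediate
8 | (2Z)-5-[(4R,5R)-5-(hydroxymethyl)-4-methyl-4,5-dihydro-1,2-oxazol-3-yl]-3-methylpent-2-en-1-ol | OC[C@@H]1ON=C(CC/C(C)=C\CO)[C@H]1C | intermediate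
9 | (2Z)-5-[(4R,5R)-5-(hydroxymethyl)-4-methyl-4,5-dihydro-1,2-oxazol-3-yl]-3-methylpent-2-enal | OC[C@@H]1ON=C(CC/C(C)=C\C=O)[C@H]1C | intermediate
10 | ethyl 3-bromo-2-oxopropanoate (ethyl bromopyruvate) | CCOC(=O)C(=O)CBr | starting material
11 | ethyl 3-acetoxy-2-oxopropanoate | CCOC(=O)C(=O)COC(C)=O | intermediate
12 | ethyl 2-(acetoxymethyl)-3,3-dibromoprop-2-enoate | CCOC(=O)C(COC(C)=O)=C(Br)Br | intermediate
13 | ethyl 2-(acetoxymethyl)-3-bromo-3-(chloromagnesio)prop-2-enoate, Mg cis to CO2Et | CCOC(=O)/C(COC(C)=O)=C(\[Mg]Cl)Br | intermediate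
14 | ethyl (2Z)-2-(acetoxymethyl)-3-bromo-3-iodoprop-2-enoate, I cis to CO2Et | CCOC(=O)/C(COC(C)=O)=C(\I)Br | intermediate
15 | open-chain (6R)-γ-hydroxy-β-bromo enoate ethyl ester, C6 carbinol cis to CO2Et, 4Z alkene, (4R,5R)-5-(hydroxymethyl)-4-methylisoxazoline terminus | OC[C@@H]1ON=C(CC/C(C)=C\[C@@H](O)/C(Br)=C(/COC(C)=O)C(=O)OCC)[C@H]1C | intermediate
16 | [(5R)-4-bromo-5-{(1Z)-4-[(4R,5R)-5-(hydroxymethyl)-4-methyl-4,5-dihydro-1,2-oxazol-3-yl]-2-methylbut-1-en-1-yl}-2-oxo-2,5-dihydrofuran-3-yl]methyl acetate | OC[C@@H]1ON=C(CC/C(C)=C\[C@H]2OC(=O)C(COC(C)=O)=C2Br)[C@H]1C | intermediate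
17 | [(5R)-4-bromo-5-{(1Z)-4-[(4R,5R)-5-formyl-4-methyl-4,5-dihydro-1,2-oxazol-3-yl]-2-methylbut-1-en-1-yl}-2-oxo-2,5-dihydrofuran-3-yl]methyl acetate | O=C[C@@H]1ON=C(CC/C(C)=C\[C@H]2OC(=O)C(COC(C)=O)=C2Br)[C@H]1C | intermediate
18 | C7 dichlorochromium(III) analogue of 17 (Cr in place of Br) | O=C[C@@H]1ON=C(CC/C(C)=C\[C@H]2OC(=O)C(COC(C)=O)=C2[Cr](Cl)Cl)[C@H]1C | intermediate
19 | ten-membered carbocycle with 4Z alkene, 6,12-butenolide (7(11)-ene, 13-OAc), C1=N–O–C9 isoxazoline bridge and free 8-OH; 6R,8R,9R,10R (10R here is the same spatial arrangement as 10S in 23, CIP priorities change) | O[C@@H]1C2=C(COC(C)=O)C(=O)O[C@@H]2/C=C(/C)CCC3=NO[C@@H]1[C@@H]3C | intermediate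
20 | tiglic acid, (2E)-2-methylbut-2-enoic acid | C/C=C(\C)C(=O)O | starting material
21 | 8-O-tigloyl ester of 19 | C/C=C(\C)C(=O)O[C@@H]1C2=C(COC(C)=O)C(=O)O[C@@H]2/C=C(/C)CCC3=NO[C@@H]1[C@@H]3C | intermediate
22 | C1 imine of the target (C1=NH, 9-OH free, configuration as in 23) | C/C=C(\C)C(=O)O[C@@H]1C2=C(COC(C)=O)C(=O)O[C@@H]2/C=C(/C)CCC(=N)[C@@H](C)[C@H]1O | intermediate
23 | CNP0281168.1, (6R,8R,9R,10S)-13-acetoxy-9-hydroxy-1-oxo-8-tigloyloxygermacra-4Z,7(11)-dien-6,12-olide | C/C=C(\C)C(=O)O[C@@H]1C2=C(COC(C)=O)C(=O)O[C@@H]2/C=C(/C)CCC(=O)[C@@H](C)[C@H]1O | target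

**Total steps:** 13. **Longest linear sequence:** 10 (steps 1–5 and 9–13).

**Steps most likely to fail**

Step 9 (Proposed new method).
- What may go wrong: nickel may fail to discriminate between the two carbon–halogen bonds and insert further into the C–Br bond of the product. The α-bromo carbenoid may undergo α-elimination. Facial selectivity on the Z-enal may be poor.
- Fallback (known chemistry): it sets out from 9 and 12 and comes back at 16.
- Dibromoacrylate 12 is converted with i-PrMgCl at −78 °C into carbenoid 13. Two equivalents are used, one being consumed by the free hydroxyl.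
- Carbenoid 13 is added directly to enal 9. The alkoxides lactonise on warming, 15 giving 16 and the (6S)-hydroxy ester F1 giving the (5S)-4-bromobutenolide alcohol F2, without facial control.
- Because C9 and C10 are already fixed, 16 and F2 are diastereomers and are separated by chromatography.
- F2 is re-equilibrated at the acidic C6–H with catalytic DBU and recycled.

Step 11.
- What may go wrong: the C7–metal species may expel the antiperiplanar lactone carboxylate from C6, opening the ring to an allenoate. It may also be protonated, or couple intermolecularly, before the strained ring closes.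
- Fallback: it sets out from 9 and 14 and comes back at 21.
- The Ni/Cr coupling of 9 with 14 is run with Mn/Et3SiCl as the turnover couple. Both the new C6 alkoxide and the primary hydroxyl are then trapped before lactonisation, giving the open-chain bis(triethylsilyl) ether ethyl ester F3.
- Swern oxidation, which attacks primary triethylsilyl ethers selectively, gives the open-chain aldehyde F4.
- The ring closure of step 11 is carried out on this β-bromo enoate, whose C6 silyloxy group is a poor nucleofuge, to give the ten-membered allylic alcohol with open ester F5.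
- Steglich esterification with 20 gives the open-ester tiglate F6.
- HF·pyridine removes the silyl group, and the C6 hydroxyl, cis to CO2Et, lactonises to 21.

Step 13.
- What may go wrong: the allylic acetate, the tiglate or the lactone C–O bond may ionise on low-valent molybdenum. The tiglate may migrate from O8 to the newly freed O9 on heating. The liberated aldol may undergo retro-aldol cleavage.
- Fallback: it sets out from 7 and comes back at 23. The isoxazoline is removed early and replaced by silyl protection.
- Raney nickel/H2/B(OH)3 in aqueous methanol converts 7 into the keto diol acetate F7.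
- Et3SiCl/imidazole gives the bis(triethylsilyl) ether F8, K2CO3/MeOH gives the allylic alcohol F9, and MnO2 gives the Z-enal F10.
- Coupling with 14 as in step 9 gives the keto bromobutenolide F11.
- Swern oxidation of the primary silyl ether gives the keto aldehyde F12.
- Ring closure as in step 11, where the aldehyde reacts in preference to the ketone, gives the 9-O-silyl macrocyclic alcohol F13.
- Steglich esterification with 20 gives the 9-O-silyl tiglate F14, and HF·pyridine at 0 °C gives 23.

**Further compounds**
F1 | step 9 | (6S)-hydroxy ester, C6 epimer of 15 | OC[C@@H]1ON=C(CC/C(C)=C\[C@H](O)/C(Br)=C(/COC(C)=O)C(=O)OCC)[C@H]1C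
F2 | step 9 | (5S)-4-bromobutenolide alcohol, C6 epimer of 16 | OC[C@@H]1ON=C(CC/C(C)=C\[C@@H]2OC(=O)C(COC(C)=O)=C2Br)[C@H]1C
F3 | step 11 | open-chain bis(triethylsilyl) ether ethyl ester (6R, C6 cis to CO2Et) | CC[Si](CC)(CC)OC[C@@H]1ON=C(CC/C(C)=C\[C@@H](O[Si](CC)(CC)CC)/C(Br)=C(/COC(C)=O)C(=O)OCC)[C@H]1C
F4 | step 11 | open-chain aldehyde (6-O-triethylsilyl, C8 formyl) | O=C[C@@H]1ON=C(CC/C(C)=C\[C@@H](O[Si](CC)(CC)CC)/C(Br)=C(/COC(C)=O)C(=O)OCC)[C@H]1C
F5 | step 11 | ten-membered allylic alcohol with open ester (8R, 6-O-triethylsilyl, C8 cis to CH2OAc) | O[C@@H]1/C(=C(\COC(C)=O)C(=O)OCC)[C@H](O[Si](CC)(CC)CC)/C=C(/C)CCC2=NO[C@@H]1[C@@H]2C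
F6 | step 11 | open-ester tiglate | C/C=C(\C)C(=O)O[C@@H]1/C(=C(\COC(C)=O)C(=O)OCC)[C@H](O[Si](CC)(CC)CC)/C=C(/C)CCC2=NO[C@@H]1[C@@H]2C
F7 | step 13 | keto diol acetate, (2Z,7S,8R)-8,9-dihydroxy-3,7-dimethyl-6-oxonon-2-en-1-yl acetate | OC[C@H](O)[C@H](C)C(=O)CC/C(C)=C\COC(C)=O
F8 | step 13 | bis(triethylsilyl) ether of F7 | CC[Si](CC)(CC)OC[C@H](O[Si](CC)(CC)CC)[C@H](C)C(=O)CC/C(C)=C\COC(C)=O
F9 | step 13 | allylic alcohol from F8 | CC[Si](CC)(CC)OC[C@H](O[Si](CC)(CC)CC)[C@H](C)C(=O)CC/C(C)=C\CO
F10 | step 13 | Z-enal from F9 | CC[Si](CC)(CC)OC[C@H](O[Si](CC)(CC)CC)[C@H](C)C(=O)CC/C(C)=C\C=O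
F11 | step 13 | keto bromobutenolide (6R, bis-silyl ether) | CC[Si](CC)(CC)OC[C@H](O[Si](CC)(CC)CC)[C@H](C)C(=O)CC/C(C)=C\[C@H]1OC(=O)C(COC(C)=O)=C1Br
F12 | step 13 | keto aldehyde (9-O-triethylsilyl) | O=C[C@H](O[Si](CC)(CC)CC)[C@H](C)C(=O)CC/C(C)=C\[C@H]1OC(=O)C(COC(C)=O)=C1Br
F13 | step 13 | 9-O-silyl macrocyclic alcohol | O[C@@H]1C2=C(COC(C)=O)C(=O)O[C@@H]2/C=C(/C)CCC(=O)[C@@H](C)[C@H]1O[Si](CC)(CC)CC
F14 | step 13 | 9-O-silyl tiglate | C/C=C(\C)C(=O)O[C@@H]1C2=C(COC(C)=O)C(=O)O[C@@H]2/C=C(/C)CCC(=O)[C@@H](C)[C@H]1O[Si](CC)(CC)CC
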